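**Retrosynthetic overview**
1. The only ring, the oxirane, is formed last by hydroxyl-directed epoxidation of the (Z)-C5=C6 allylic alcohol; before that only protecting groups are removed.
2. C7–C8 and C10–C11 come from two boron anti-aldol reactions on the symmetrical ketone 1,5-bis(PMBO)pentan-3-one: first with the C1–C7 (Z,Z)-dienal (chiral boron reagent), then with the C11–C15 aldehyde (1,4-induction from C8).
3. Key disconnection C8–C9/C9–C10: the keto carbon C9 enters as lithiated 1,3-dithiane (acyl-anion equivalent, used as a formyl-dianion linchpin) and is joined in one flask to two oxirane carbons.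
4. The same umpolung (C12–C13: propanoyl anion as lithiated 2-ethyl-1,3-dithiane, made from propanal, plus oxirane) gives the C11–C15 aldehyde with C13 still masked.
5. The dienal comes from (R)-Roche ester by Z-Wittig, α-iodo-Wittig and lithium–iodine exchange/formylation.

**Assumptions**
- Atom labels: C1–C15 follow the chain of the target SMILES from the propenyl CH3 (C1) to the ethyl CH3 (C15); C8′ and C10′ are the hydroxymethyl carbons on C8 and C10.
- The open-chain keto form is the target as drawn; in solution it is expected to equilibrate with its six-membered C13 hemiketal (closed by the C10′ hydroxyl).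
- L*2BBr = bis{[(1R,2R,5S)-2-isopropyl-5-methylcyclohexyl]methyl}bromoborane (two steps from (+)-menthone); it is taken to be the antipode that gives adduct 22, and the reagent from (−)-menthone is used if the sense is the opposite.

**Route**

Step 1
Reactants: 1 1,3-dithiane; 2 oxirane (ethylene oxide, 2 equiv)
Product: 5 2,2-bis(2-hydroxyethyl)-1,3-dithiane, via 2-lithio-1,3-dithiane 3 (not isolated), via lithium 2-(1,3-dithian-2-yl)ethanolate 4 (not isolated)
Conditions: n-BuLi, THF, −30 °C; 2, −78 to 0 °C; n-BuLi, −20 °C; 2, −78 °C to rt; H2O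
Reagents that add atoms: none
Why: Corey–Seebach umpolung: the lithiated dithiane is an acyl-anion equivalent, so the future keto carbon C9 opens oxirane twice by SN2 attack, forming C8–C9 and C9–C10 and bringing in both C8′/C10′ oxygens; no stereocenter is formed.

Step 2
Reactants: 5 2,2-bis(2-hydroxyethyl)-1,3-dithiane
Product: 6 2,2-bis{2-[(4-methoxybenzyl)oxy]ethyl}-1,3-dithiane
Conditions: NaH, 4-MeOC6H4CH2Cl, n-Bu4NI (cat.), THF/DMF, 0 °C to rt
Reagents that add atoms: 4-methoxybenzyl chloride, COc1ccc(CCl)cc1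
Why: Williamson etherification; the PMB ethers are the hydrogen-bond-accepting ethers needed for the later 1,4-induction and can be removed oxidatively at the end.

Step 3
Reactants: 6 2,2-bis{2-[(4-methoxybenzyl)oxy]ethyl}-1,3-dithiane
Product: 7 1,5-bis[(4-methoxybenzyl)oxy]pentan-3-one
Conditions: MeI, CaCO3, MeCN/H2O (4:1), 45 °C
Reagents that add atoms: water, O
Why: S-methylation/hydrolysis of the dithiane under neutral, buffered conditions reveals the C9 ketone without touching the PMB ethers or causing β-elimination.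

Step 4
Reactants: 8 propanal
Product: 9 2-ethyl-1,3-dithiane
Conditions: HS(CH2)3SH, BF3·OEt2 (cat.), CH2Cl2, 0 °C to rt
Reagents that add atoms: propane-1,3-dithiol, SCCCS
Why: Lewis-acid-catalysed thioacetalisation of the aldehyde turns the electrophilic carbonyl carbon (future C13, already carrying C14–C15) into a carbon that can be lithiated; no stereocenter.

Step 5
Reactants: 9 2-ethyl-1,3-dithiane; 2 oxirane
Product: 11 2-(2-ethyl-1,3-dithian-2-yl)ethanol, via 2-ethyl-2-lithio-1,3-dithiane 10 (not isolated)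
Conditions: n-BuLi, THF, −20 °C; 2, −78 °C to rt; H2O
Reagents that add atoms: none
Why: Corey–Seebach umpolung: the lithiated 2-ethyl-1,3-dithiane is a propanoyl-anion equivalent that forms C12–C13 by SN2 opening of oxirane; no stereocenter.

Step 6
Reactants: 11 2-(2-ethyl-1,3-dithian-2-yl)ethanol
Product: 12 (2-ethyl-1,3-dithian-2-yl)acetaldehyde
Conditions: SO3·pyridine, DMSO, i-Pr2NEt, CH2Cl2, 0 °C
Reagents that add atoms: none
Why: Parikh–Doering oxidation gives the aldehyde without oxidising the dithiane sulfur.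

Step 7
Reactants: 13 methyl (R)-3-hydroxy-2-methylpropanoate
Product: 14 methyl (R)-2-methyl-3-[(triethylsilyl)oxy]propanoate
Conditions: Et3SiCl, imidazole, CH2Cl2, 0 °C
Reagents that add atoms: chlorotriethylsilane, CC[Si](Cl)(CC)CC
Why: Silylation of the primary alcohol; triethylsilyl is chosen because a primary triethylsilyl ether can later be oxidised directly under Swern conditions; C4 comes from the chiral pool.

Step 8
Reactants: 14 methyl (R)-2-methyl-3-[(triethylsilyl)oxy]propanoate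
Product: 16 triethyl{[(2S,3Z)-2-methylpent-3-en-1-yl]oxy}silane, via (R)-2-methyl-3-[(triethylsilyl)oxy]propanal 15 (not isolated)
Conditions: i-Bu2AlH, CH2Cl2, −78 °C; then EtPPh3Br, NaN(SiMe3)2, THF, −78 °C to rt
Reagents that add atoms: ethyltriphenylphosphonium bromide, CC[P+](c1ccccc1)(c1ccccc1)c1ccccc1.[Br-]
Why: Low-temperature ester-to-aldehyde reduction followed at once by a salt-free Wittig reaction of the non-stabilised ylide gives the Z-alkene (kinetic oxaphosphetane) without epimerising C4; the R to S change is only a priority change.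

Step 9
Reactants: 16 triethyl{[(2S,3Z)-2-methylpent-3-en-1-yl]oxy}silane
Product: 18 (2Z,4S,5Z)-2-iodo-4-methylhepta-2,5-diene, via (2S,3Z)-2-methylpent-3-enal 17 (not isolated)
Conditions: (COCl)2, DMSO, CH2Cl2, −78 to −40 °C; i-Pr2NEt, −78 °C; then [Ph3PCH(I)CH3]I, NaN(SiMe3)2, THF, −78 to −20 °C
Reagents that add atoms: (1-iodoethyl)triphenylphosphonium iodide, CC(I)[P+](c1ccccc1)(c1ccccc1)c1ccccc1.[I-]
Why: Direct Swern oxidation of the primary silyl ether gives the labile β,γ-unsaturated aldehyde, which is used cold and at once in a Stork–Zhao-type α-iodo-Wittig reaction that places iodine cis to C4 (Z).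

Step 10
Reactants: 18 (2Z,4S,5Z)-2-iodo-4-methylhepta-2,5-diene
Product: 20 (2Z,4S,5Z)-2,4-dimethylhepta-2,5-dienal, via [(2E,4S,5Z)-4-methylhepta-2,5-dien-2-yl]lithium 19 (not isolated)
Conditions: t-BuLi (2.1 equiv), Et2O, −78 °C; DMF, −78 to 0 °C; H2O
Reagents that add atoms: N,N-dimethylformamide, CN(C)C=O
Why: Lithium–iodine exchange and formylation both proceed with retention of alkene geometry, so the aldehyde carbon C7 ends up cis to C4 (the 2E label of 19 is only a priority change).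

Step 11
Reactants: 7 1,5-bis[(4-methoxybenzyl)oxy]pentan-3-one (1.5 equiv); 20 (2Z,4S,5Z)-2,4-dimethylhepta-2,5-dienal
Product: 22 (4R,5S,6Z,8S,9Z)-5-hydroxy-1-[(4-methoxybenzyl)oxy]-4-{[(4-methoxybenzyl)oxy]methyl}-6,8-dimethylundeca-6,9-dien-3-one, via (E)-enol dialkylborinate 21 (not isolated)
Conditions: L*2BBr, Et3N, Et2O, −78 °C; 20, −78 to −25 °C; MeOH, NaH2PO4/Na2HPO4 buffer (pH 7)
Reagents that add atoms: none
Why: Reagent-controlled boron anti-aldol (Gennari–Paterson chiral bromoborane): the (E)-enol borinate reacts through a Zimmerman–Traxler chair to give the 7,8-anti adduct, and the chiral ligands choose the enolate face, setting C7 (S) and C8 (R); the minor isomer is a diastereomer (20 is enantiopure) and is removed by chromatography.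

Step 12
Reactants: 22 the aldol adduct above
Product: 23 (4R,5S,6Z,8S,9Z)-1-[(4-methoxybenzyl)oxy]-4-{[(4-methoxybenzyl)oxy]methyl}-6,8-dimethyl-5-[(triethylsilyl)oxy]undeca-6,9-dien-3-one
Conditions: Et3SiOTf, 2,6-lutidine, CH2Cl2, −78 °C
Reagents that add atoms: triethylsilyl trifluoromethanesulfonate, CC[Si](CC)(CC)OS(=O)(=O)C(F)(F)F
Why: Silylation of the C7 hydroxyl; a non-coordinating silyl ether keeps the next enolisation clean and leaves the C8′ PMB ether as the only directing oxygen.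

Step 13
Reactants: 23 the silyl ether above; 12 (2-ethyl-1,3-dithian-2-yl)acetaldehyde
Product: 25 (2S,3S,5R,6S,7Z,9S,10Z)-1-(2-ethyl-1,3-dithian-2-yl)-2-hydroxy-3,5-bis{[(4-methoxybenzyl)oxy]methyl}-7,9-dimethyl-6-[(triethylsilyl)oxy]dodeca-7,10-dien-4-one, via (E)-enol dicyclohexylborinate 24 (not isolated)
Conditions: (c-C6H11)2BCl, Et3N, Et2O, 0 °C; 12, −78 to −20 °C; MeOH, NaH2PO4/Na2HPO4 buffer (pH 7), SiO2
Reagents that add atoms: none
Why: Paterson boron anti-aldol: the CH2 side is enolised to the (E)-enol borinate and the chair transition state gives 10,11-anti; with the C8–H eclipsing the enolate (A(1,3) strain) the aldehyde approaches on the CH2OPMB side, away from the C7 branch (1,4-syn induction), setting C10 (S) and C11 (S).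

Step 14
Reactants: 25 the bis-aldol adduct above
Product: 26 (2S,3S,5R,6S,7Z,9S,10Z)-1-(2-ethyl-1,3-dithian-2-yl)-2,6-dihydroxy-3,5-bis{[(4-methoxybenzyl)oxy]methyl}-7,9-dimethyldodeca-7,10-dien-4-one
Conditions: HF·pyridine, pyridine, THF, 0 °C
Reagents that add atoms: none
Why: Buffered fluoride desilylation frees the C7 hydroxyl and leaves the PMB ethers, the dithiane and the β-hydroxy ketone intact.

Step 15
Reactants: 26 the diol above
Product: 27 (5S,6S,8R,9S,10Z,12S,13Z)-5,9-dihydroxy-6,8-bis{[(4-methoxybenzyl)oxy]methyl}-10,12-dimethylpentadeca-10,13-diene-3,7-dione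
Conditions: MeI, CaCO3, MeCN/H2O (4:1), 40 °C
Reagents that add atoms: water, O
Why: Neutral S-methylation/hydrolysis unmasks the C13 ketone without acid or oxidant, so the alkenes, PMB ethers and both aldol units survive and no α-stereocenter is epimerised.

Step 16
Reactants: 27 the diketone above
Product: 28 (5S,6S,8R,9S,10Z,12S,13Z)-5,9-dihydroxy-6,8-bis(hydroxymethyl)-10,12-dimethylpentadeca-10,13-diene-3,7-dione
Conditions: DDQ, CH2Cl2/NaH2PO4/Na2HPO4 buffer (pH 7), 0 °C
Reagents that add atoms: none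
Why: Oxidative PMB cleavage (benzylic hydride abstraction, then hydrolysis of the oxocarbenium ion) in a wet buffered medium frees both primary alcohols; water prevents anisylidene acetal formation and the alkenes are not attacked at 0 °C.

Step 17
Reactants: 28 the tetraol above
Product: 29 myriaporone 4, (5S,6S,8R,9S)-5,9-dihydroxy-6,8-bis(hydroxymethyl)-9-{(2R,3S)-2-methyl-3-[(2S,3Z)-pent-3-en-2-yl]oxiran-2-yl}nonane-3,7-dione
Conditions: mCPBA, NaHCO3, CH2Cl2, −20 °C
Reagents that add atoms: 3-chloroperoxybenzoic acid, OOC(=O)c1cccc(Cl)c1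
Why: Hydroxyl-directed (Henbest) peracid epoxidation: in the A(1,3)-minimised conformer the C7 hydroxyl delivers the peracid to one face of the trisubstituted Z-alkene (threo), setting C5 (S) and C6 (R); syn addition keeps C4 and C7 cis, and the directed trisubstituted alkene reacts far faster than the Z-propenyl group.

**Compound list**
1 | 1,3-dithiane | C1CSCSC1 | starting material
2 | oxirane (ethylene oxide) | C1CO1 | starting material
3 | 2-lithio-1,3-dithiane | [Li]C1SCCCS1 | intermediate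
4 | lithium 2-(1,3-dithian-2-yl)ethanolate | [Li+].[O-]CCC1SCCCS1 | intermediate
5 | 2,2-bis(2-hydroxyethyl)-1,3-dithiane | OCCC1(CCO)SCCCS1 | intermediate
6 | 2,2-bis{2-[(4-methoxybenzyl)oxy]ethyl}-1,3-dithiane | COc1ccc(COCCC2(CCOCc3ccc(OC)cc3)SCCCS2)cc1 | intermediate
7 | 1,5-bis[(4-methoxybenzyl)oxy]pentan-3-one | COc1ccc(COCCC(=O)CCOCc2ccc(OC)cc2)cc1 | intermediate
8 | propanal | CCC=O | starting material
9 | 2-ethyl-1,3-dithiane | CCC1SCCCS1 | intermediate
10 | 2-ethyl-2-lithio-1,3-dithiane | CCC1([Li])SCCCS1 | intermediate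
11 | 2-(2-ethyl-1,3-dithian-2-yl)ethanol | CCC1(CCO)SCCCS1 | intermediate
12 | (2-ethyl-1,3-dithian-2-yl)acetaldehyde | CCC1(CC=O)SCCCS1 | intermediate
13 | methyl (R)-3-hydroxy-2-methylpropanoate | COC(=O)[C@H](C)CO | starting material
14 | methyl (R)-2-methyl-3-[(triethylsilyl)oxy]propanoate | COC(=O)[C@H](C)CO[Si](CC)(CC)CC | intermediate
15 | (R)-2-methyl-3-[(triethylsilyl)oxy]propanal | O=C[C@H](C)CO[Si](CC)(CC)CC | intermediate
16 | triethyl{[(2S,3Z)-2-methylpent-3-en-1-yl]oxy}silane | C/C=C\[C@H](C)CO[Si](CC)(CC)CC | intermediate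
17 | (2S,3Z)-2-methylpent-3-enal | C/C=C\[C@H](C)C=O | intermediate
18 | (2Z,4S,5Z)-2-iodo-4-methylhepta-2,5-diene | C/C=C\[C@H](C)/C=C(/C)I | intermediate
19 | [(2E,4S,5Z)-4-methylhepta-2,5-dien-2-yl]lithium | C/C=C\[C@H](C)/C=C(/C)[Li] | intermediate
20 | (2Z,4S,5Z)-2,4-dimethylhepta-2,5-dienal | C/C=C\[C@H](C)/C=C(/C)C=O | intermediate
21 | (E)-1,5-bis[(4-methoxybenzyl)oxy]pent-2-en-3-yl bis{[(1R,2R,5S)-2-isopropyl-5-methylcyclohexyl]methyl}borinate | COc1ccc(COC/C=C(/OB(C[C@@H]2C[C@@H](C)CC[C@@H]2C(C)C)C[C@@H]3C[C@@H](C)CC[C@@H]3C(C)C)CCOCc4ccc(OC)cc4)cc1 | intermediate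
22 | (4R,5S,6Z,8S,9Z)-5-hydroxy-1-[(4-methoxybenzyl)oxy]-4-{[(4-methoxybenzyl)oxy]methyl}-6,8-dimethylundeca-6,9-dien-3-one | C/C=C\[C@H](C)/C=C(/C)[C@@H](O)[C@@H](COCc1ccc(OC)cc1)C(=O)CCOCc1ccc(OC)cc1 | intermediate
23 | (4R,5S,6Z,8S,9Z)-1-[(4-methoxybenzyl)oxy]-4-{[(4-methoxybenzyl)oxy]methyl}-6,8-dimethyl-5-[(triethylsilyl)oxy]undeca-6,9-dien-3-one | C/C=C\[C@H](C)/C=C(/C)[C@@H](O[Si](CC)(CC)CC)[C@@H](COCc1ccc(OC)cc1)C(=O)CCOCc1ccc(OC)cc1 | intermediate
24 | (E)-enol dicyclohexylborinate of 23 (boron on the C9 oxygen, C9=C10 double bond) | C/C=C\[C@H](C)/C=C(/C)[C@@H](O[Si](CC)(CC)CC)[C@@H](COCc1ccc(OC)cc1)/C(OB(C2CCCCC2)C3CCCCC3)=C\COCc4ccc(OC)cc4 | intermediate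
25 | (2S,3S,5R,6S,7Z,9S,10Z)-1-(2-ethyl-1,3-dithian-2-yl)-2-hydroxy-3,5-bis{[(4-methoxybenzyl)oxy]methyl}-7,9-dimethyl-6-[(triethylsilyl)oxy]dodeca-7,10-dien-4-one | C/C=C\[C@H](C)/C=C(/C)[C@@H](O[Si](CC)(CC)CC)[C@@H](COCc1ccc(OC)cc1)C(=O)[C@@H](COCc1ccc(OC)cc1)[C@@H](O)CC1(CC)SCCCS1 | intermediate
26 | (2S,3S,5R,6S,7Z,9S,10Z)-1-(2-ethyl-1,3-dithian-2-yl)-2,6-dihydroxy-3,5-bis{[(4-methoxybenzyl)oxy]methyl}-7,9-dimethyldodeca-7,10-dien-4-one | C/C=C\[C@H](C)/C=C(/C)[C@@H](O)[C@@H](COCc1ccc(OC)cc1)C(=O)[C@@H](COCc1ccc(OC)cc1)[C@@H](O)CC1(CC)SCCCS1 | intermediate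
27 | (5S,6S,8R,9S,10Z,12S,13Z)-5,9-dihydroxy-6,8-bis{[(4-methoxybenzyl)oxy]methyl}-10,12-dimethylpentadeca-10,13-diene-3,7-dione | C/C=C\[C@H](C)/C=C(/C)[C@@H](O)[C@@H](COCc1ccc(OC)cc1)C(=O)[C@@H](COCc1ccc(OC)cc1)[C@@H](O)CC(=O)CC | intermediate
28 | (5S,6S,8R,9S,10Z,12S,13Z)-5,9-dihydroxy-6,8-bis(hydroxymethyl)-10,12-dimethylpentadeca-10,13-diene-3,7-dione | C/C=C\[C@H](C)/C=C(/C)[C@@H](O)[C@@H](CO)C(=O)[C@@H](CO)[C@@H](O)CC(=O)CC | intermediate
29 | myriaporone 4 | C/C=C\[C@H](C)[C@@H]1O[C@]1(C)[C@@H](O)[C@@H](CO)C(=O)[C@@H](CO)[C@@H](O)CC(=O)CC | target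

**Step count and risks**

Total step count: 17. Longest linear sequence: 11 steps (13 to 29, steps 7–17).

Steps most likely to fail:

Step 9. The β,γ-unsaturated aldehyde 17 can epimerise or conjugate, and the α-iodo-Wittig reaction is often only moderate in yield and Z-selectivity. The fallback sets out from 16 and comes back at 20. n-Bu4NF (THF, 0 °C) frees (2S,3Z)-2-methylpent-3-en-1-ol F1. Dess–Martin periodinane buffered with NaHCO3 then gives aldehyde 17, which is used cold and at once in a Still–Gennari olefination (ethyl 2-[bis(2,2,2-trifluoroethoxy)phosphoryl]propanoate, KN(SiMe3)2, 18-crown-6, THF, −78 °C) to give ethyl (2Z,4S,5Z)-2,4-dimethylhepta-2,5-dienoate F2. i-Bu2AlH (CH2Cl2, −78 °C) reduces it to (2Z,4S,5Z)-2,4-dimethylhepta-2,5-dien-1-ol F3, and MnO2 (CH2Cl2, rt) oxidises F3 to enal 20. This replaces the iodo-Wittig/organolithium sequence by a Horner–Wadsworth–Emmons/redox sequence, at the cost of two extra steps.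

Step 11. The chiral bromoborane may give modest selectivity, may attack the PMB ethers, or may isomerise the Z-enal. The fallback sets out from 7 and 20 and comes back at 22. The aldol is run with achiral (c-C6H11)2BCl/Et3N (Et2O, 0 °C, then 20 at −78 to −20 °C), which is known to tolerate PMB ethers. Because 20 is a single enantiomer, the two anti adducts are diastereomers: 22 and (4S,5R,6Z,8S,9Z)-5-hydroxy-1-[(4-methoxybenzyl)oxy]-4-{[(4-methoxybenzyl)oxy]methyl}-6,8-dimethylundeca-6,9-dien-3-one F4. They are separated by chromatography, so absolute control comes from the Roche-ester stereocenter by separation instead of from a chiral reagent, and at most half of the material is used.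

Step 13. The level of 1,4-induction from C8 in this new substrate is not proven, and the hindered aldehyde 12 may react slowly. The fallback sets out from 7 (together with 12 and 20) and comes back at 26; it reverses the order of the two aldol reactions. Ketone 7 and aldehyde 12, with the bromoborane antipode that gives the (4S,5S) adduct (Et3N, Et2O, −78 °C), give (4S,5S)-6-(2-ethyl-1,3-dithian-2-yl)-5-hydroxy-1-[(4-methoxybenzyl)oxy]-4-{[(4-methoxybenzyl)oxy]methyl}hexan-3-one F5. Et3SiOTf/2,6-lutidine then gives (4S,5S)-6-(2-ethyl-1,3-dithian-2-yl)-1-[(4-methoxybenzyl)oxy]-4-{[(4-methoxybenzyl)oxy]methyl}-5-[(triethylsilyl)oxy]hexan-3-one F6. Enolisation with (c-C6H11)2BCl/Et3N and addition of the reactive, non-enolisable enal 20 gives (2S,3S,5R,6S,7Z,9S,10Z)-1-(2-ethyl-1,3-dithian-2-yl)-6-hydroxy-3,5-bis{[(4-methoxybenzyl)oxy]methyl}-7,9-dimethyl-2-[(triethylsilyl)oxy]dodeca-7,10-dien-4-one F7; the C10 stereocenter is now the directing one. HF·pyridine (pyridine, THF, 0 °C) removes the silyl group to give diol 26.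

**Further compounds**
F1 | step 9 | (2S,3Z)-2-methylpent-3-en-1-ol | C/C=C\[C@H](C)CO
F2 | step 9 | ethyl (2Z,4S,5Z)-2,4-dimethylhepta-2,5-dienoate | C/C=C\[C@H](C)/C=C(/C)C(=O)OCC
F3 | step 9 | (2Z,4S,5Z)-2,4-dimethylhepta-2,5-dien-1-ol | C/C=C\[C@H](C)/C=C(/C)CO
F4 | step 11 | (4S,5R,6Z,8S,9Z)-5-hydroxy-1-[(4-methoxybenzyl)oxy]-4-{[(4-methoxybenzyl)oxy]methyl}-6,8-dimethylundeca-6,9-dien-3-one | C/C=C\[C@H](C)/C=C(/C)[C@H](O)[C@H](COCc1ccc(OC)cc1)C(=O)CCOCc1ccc(OC)cc1
F5 | step 13 | (4S,5S)-6-(2-ethyl-1,3-dithian-2-yl)-5-hydroxy-1-[(4-methoxybenzyl)oxy]-4-{[(4-methoxybenzyl)oxy]methyl}hexan-3-one | COc1ccc(COCCC(=O)[C@@H](COCc2ccc(OC)cc2)[C@@H](O)CC2(CC)SCCCS2)cc1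
F6 | step 13 | (4S,5S)-6-(2-ethyl-1,3-dithian-2-yl)-1-[(4-methoxybenzyl)oxy]-4-{[(4-methoxybenzyl)oxy]methyl}-5-[(triethylsilyl)oxy]hexan-3-one | COc1ccc(COCCC(=O)[C@@H](COCc2ccc(OC)cc2)[C@@H](O[Si](CC)(CC)CC)CC2(CC)SCCCS2)cc1
F7 | step 13 | (2S,3S,5R,6S,7Z,9S,10Z)-1-(2-ethyl-1,3-dithian-2-yl)-6-hydroxy-3,5-bis{[(4-methoxybenzyl)oxy]methyl}-7,9-dimethyl-2-[(triethylsilyl)oxy]dodeca-7,10-dien-4-one | C/C=C\[C@H](C)/C=C(/C)[C@@H](O)[C@@H](COCc1ccc(OC)cc1)C(=O)[C@@H](COCc1ccc(OC)cc1)[C@@H](O[Si](CC)(CC)CC)CC1(CC)SCCCS1
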